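Cuts: (a) the upper interflavan bond, top C4–middle C8; (b) middle C4–C4a; (c) the middle C2–O1 aryl ether; (d) the middle C3–C4 bond, back to a chalcone from an 8-formyl bottom flavan; the bottom and top flavans go back to one epoxy aryl ether.
Enabling feature: middle C4 carries C8 of the 2,4,6-trioxygenated ring A of the bottom unit and sits trans to the middle 3-OH, the pattern left when C4a (ortho carbon of the future middle ring A) opens a trans-epoxide at its benzylic end.
Forward order: bottom ring C (epoxy-arene closure), C8 bromination and formylation, chalcone, epoxide, aryl ether, middle ring C (key closure), then the top unit is joined by a flavan-4-yl cation coupling and all benzyl groups are removed.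
Stereochemistry: C2 and C3 of the bottom and top units come from a Sharpless kinetic resolution followed by Mitsunobu inversion; middle C3 and C4 from a poly-D-leucine epoxidation and anti epoxide opening; middle C2 from chelation-controlled reduction followed by Mitsunobu inversion; top C4 from attack anti to its 3-benzyloxy group.
Target read as epiafzelechin-(4β→8)-ent-epiafzelechin-(4α→8)-epiafzelechin: top and bottom units (2R,3R), middle unit (2S,3S), both C4 links 3,4-trans.

Key step: step 12

Assumption: 3,5-bis(benzyloxy)phenol, poly-D-leucine and an ethereal Zn(BH4)2 stock solution are taken as available reagents, and the usual enantiomer and face preference of the Sharpless kinetic resolution is taken to hold for the aryl vinyl carbinol 3.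
Abbreviations: Bn = benzyl; Fl = (2R,3R)-3,5,7-tris(benzyloxy)-2-[4-(benzyloxy)phenyl]chroman-8-yl (protected bottom flavan bonded through C8); flavan numbering O1, C2, C3, C4, C4a, C5–C8, C8a.

Step 1
Reactants: 1 4-(benzyloxy)benzaldehyde; 2 vinylmagnesium bromide
Product: 3 rac-1-[4-(benzyloxy)phenyl]prop-2-en-1-ol
Conditions: THF, 0 °C; then H2O
Reagents that add atoms: none
Why: Grignard addition of the vinyl nucleophile to the aromatic aldehyde should give the racemic secondary allylic alcohol that is resolved in step 2.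

Step 2
Reactants: 3 rac-1-[4-(benzyloxy)phenyl]prop-2-en-1-ol
Product: 4 (S)-[4-(benzyloxy)phenyl][(2R)-oxiran-2-yl]methanol (erythro)
Conditions: Ti(OiPr)4 (0.2 equiv), L-(+)-DIPT (0.25 equiv), t-BuOOH (0.6 equiv), 4 Å MS, CH2Cl2, −20 °C
Reagents that add atoms: tert-butyl hydroperoxide CC(C)(C)OO
Why: Sharpless kinetic resolution, in which the L-(+)-tartrate catalyst should epoxidize the (R)-enantiomer of the aryl vinyl carbinol far faster than its antipode and on the face that gives the erythro (anti) epoxy alcohol, so both stereocenters of 4 are set by the tartrate while the (S)-enantiomer of 3 stays behind.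

Step 3
Reactants: 4 (S)-[4-(benzyloxy)phenyl][(2R)-oxiran-2-yl]methanol; 5 3,5-bis(benzyloxy)phenol
Product: 6 (2R)-2-{(R)-[3,5-bis(benzyloxy)phenoxy][4-(benzyloxy)phenyl]methyl}oxirane (threo)
Conditions: PPh3, DIAD, THF, 0 °C → rt
Reagents that add atoms: none
Why: Mitsunobu etherification displaces the oxyphosphonium group by the phenoxide in an SN2 sense and so inverts the carbinol carbon, turning the erythro epoxy alcohol into the threo ether that maps onto a 2,3-cis flavan, while the oxirane is a spectator under these near-neutral conditions.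

Step 4
Reactants: 6 (2R)-2-{(R)-[3,5-bis(benzyloxy)phenoxy][4-(benzyloxy)phenyl]methyl}oxirane
Product: 7 (2R,3R)-5,7-bis(benzyloxy)-2-[4-(benzyloxy)phenyl]chroman-3-ol (5,7,4'-tri-O-benzylepiafzelechin)
Conditions: AuCl3 (5 mol %), AgOTf (15 mol %), ClCH2CH2Cl, rt
Reagents that add atoms: none
Why: Intramolecular Friedel–Crafts epoxy-arene cyclization catalysed by trivalent gold, in which the activated terminal epoxide is attacked at its CH2 carbon by an ortho carbon of the 3,5-dioxygenated aryl ether in a 6-endo closure that breaks neither C–O bond at the two stereocenters and should therefore deliver ring C with the 2,3-cis relation.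

Step 5
Reactants: 7 (2R,3R)-5,7-bis(benzyloxy)-2-[4-(benzyloxy)phenyl]chroman-3-ol
Product: 8 (2R,3R)-5,7-bis(benzyloxy)-2-[4-(benzyloxy)phenyl]-8-bromochroman-3-ol
Conditions: NBS, CH2Cl2, −78 → 0 °C
Reagents that add atoms: N-bromosuccinimide O=C1CCC(=O)N1Br
Why: Electrophilic aromatic bromination of the 5,7-dioxygenated ring A of benzylated flavan-3-ols by NBS at low temperature is expected at C8 in preference to C6, and the bromine serves later both as the handle for formylation and as the C8 cap of the top unit.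

Step 6
Reactants: 8 (2R,3R)-5,7-bis(benzyloxy)-2-[4-(benzyloxy)phenyl]-8-bromochroman-3-ol
Product: 9 (2R,3R)-3,5,7-tris(benzyloxy)-2-[4-(benzyloxy)phenyl]-8-bromochromane
Conditions: NaH, BnBr, DMF, 0 °C → rt
Reagents that add atoms: benzyl bromide BrCc1ccccc1
Why: Williamson etherification of the secondary alkoxide masks the 3-hydroxyl against the organolithium, the second Mitsunobu reaction and the cationic steps, and keeps all protecting groups removable by one hydrogenolysis.

Step 7
Reactants: 9 (2R,3R)-3,5,7-tris(benzyloxy)-2-[4-(benzyloxy)phenyl]-8-bromochromane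
Product: 11 (2R,3R)-3,5,7-tris(benzyloxy)-2-[4-(benzyloxy)phenyl]chromane-8-carbaldehyde (Fl–CHO), via 8-lithiochromane 10 (not isolated)
Conditions: n-BuLi, THF, −78 °C; DMF, −78 → 0 °C; then H2O
Reagents that add atoms: N,N-dimethylformamide CN(C)C=O; n-butyllithium CCCC[Li] (lithium of 10 only)
Why: Bromine–lithium exchange at −78 °C is faster than benzylic deprotonation, and formylation of the aryllithium by DMF places the one-carbon unit unambiguously at C8.

Step 8
Reactants: 11 Fl–CHO; 12 1-[4-(benzyloxy)phenyl]ethan-1-one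
Product: 13 (E)-1-[4-(benzyloxy)phenyl]-3-Fl-prop-2-en-1-one
Conditions: KOH, EtOH/THF, 40 °C
Reagents that add atoms: none
Why: Claisen–Schmidt condensation of the non-enolizable aryl aldehyde with the acetophenone enolate, followed by dehydration, should give the thermodynamically favoured (E)-enone, and the fully benzylated flavan has no site that base can epimerize.

Step 9
Reactants: 13 (E)-1-[4-(benzyloxy)phenyl]-3-Fl-prop-2-en-1-one
Product: 14 [4-(benzyloxy)phenyl][(2S,3R)-3-Fl-oxiran-2-yl]methanone (trans)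
Conditions: poly-D-leucine, urea·H2O2, DBU, THF, rt
Reagents that add atoms: hydrogen peroxide OO (supplied as its urea adduct NC(N)=O.OO)
Why: Juliá–Colonna epoxidation, in which hydroperoxide adds to the enone inside the helical polypeptide and the enolate closes to the trans-epoxide, the D-configured polymer (mirror image of the poly-L-leucine that gives (2R,3S)-epoxychalcone) being expected to impose the (2S,3R) oxirane regardless of the remote flavan stereocenters.

Step 10
Reactants: 14 [4-(benzyloxy)phenyl][(2S,3R)-3-Fl-oxiran-2-yl]methanone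
Product: 15 (R)-[4-(benzyloxy)phenyl][(2R,3R)-3-Fl-oxiran-2-yl]methanol (erythro)
Conditions: Zn(BH4)2, Et2O/CH2Cl2, −30 °C; then H2O
Reagents that add atoms: none
Why: Chelation-controlled hydride reduction, in which zinc bridges the carbonyl and oxirane oxygens and hydride adds from the side of the oxirane hydrogen, should give the erythro (anti) epoxy alcohol with the new carbinol center R.

Step 11
Reactants: 15 (R)-[4-(benzyloxy)phenyl][(2R,3R)-3-Fl-oxiran-2-yl]methanol; 5 3,5-bis(benzyloxy)phenol
Product: 16 (2S,3R)-2-{(S)-[3,5-bis(benzyloxy)phenoxy][4-(benzyloxy)phenyl]methyl}-3-Fl-oxirane (threo; trans-epoxide)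
Conditions: PPh3, DIAD, toluene, 0 °C → rt
Reagents that add atoms: none
Why: Mitsunobu etherification with inversion converts the erythro alcohol into the threo ether with the (S) configuration of the future middle C2, the adjacent oxirane inductively disfavouring ionization of the benzylic oxyphosphonium ion so that SN2 displacement should prevail.

Step 12
Reactants: 16 (2S,3R)-2-{(S)-[3,5-bis(benzyloxy)phenoxy][4-(benzyloxy)phenyl]methyl}-3-Fl-oxirane
Product: 17 5,7,4'-tri-O-benzyl-ent-epiafzelechin-(4α→8)-3,5,7,4'-tetra-O-benzylepiafzelechin (middle unit 2S,3S,4S; free 3-OH)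
Conditions: (CF3)2CHOH/CH2Cl2 (1:4), 0.005 M, 0 °C → rt
Reagents that add atoms: none
Why: Hydrogen bonding from hexafluoroisopropanol polarizes the oxirane and weakens its C4–O bond, whose carbon is benzylic to the 2,4,6-trioxygenated ring A of the bottom unit, and the ortho carbon of the tethered 3,5-bis(benzyloxy)phenyl ether attacks that carbon, rearomatization then leaving the pyran ring with a free 3-hydroxyl. The closest known reaction type is the intramolecular Friedel–Crafts epoxy-arene cyclization of aryl 3-aryl-2,3-epoxypropyl ethers to trans-4-arylchroman-3-ols, promoted by fluorinated alcohols or by AuCl3 with AgOTf. Ring C of the middle unit closes in the 6-endo mode through the new C4–C4a bond. The only new stereocenter, C4, is controlled by the trans-epoxide, since attack anti to the departing oxygen gives the 3,4-trans relation and a free benzylic cation would be captured anti to the C3 oxygen with the same outcome, while C2 and C3 are carried through unchanged. The step needs 6-endo over 5-exo selectivity, which the benzylic stabilization at C4 (absent at C3) secures, and a single regiochemistry on the nucleophilic ring, which is guaranteed because the two ortho carbons of the symmetric ether are equivalent. High dilution and low temperature are chosen so that capture by the tethered arene outruns hydride shift or intermolecular alkylation.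

Step 13
Reactants: 9 (2R,3R)-3,5,7-tris(benzyloxy)-2-[4-(benzyloxy)phenyl]-8-bromochromane
Product: 18 (2R,3R,4S)-3,5,7-tris(benzyloxy)-2-[4-(benzyloxy)phenyl]-8-bromo-4-(2-ethoxyethoxy)chromane (3,4-trans)
Conditions: DDQ, HOCH2CH2OEt, CH2Cl2, rt
Reagents that add atoms: 2-ethoxyethanol CCOCCO
Why: Oxidative benzylic etherification, in which DDQ abstracts hydride from C4 of the electron-rich flavan and 2-ethoxyethanol traps the cation anti to the 3-benzyloxy group, the C4 configuration being of no consequence because this ether is ionized again in step 14.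

Step 14
Reactants: 17 5,7,4'-tri-O-benzyl-ent-epiafzelechin-(4α→8)-3,5,7,4'-tetra-O-benzylepiafzelechin; 18 (2R,3R,4S)-3,5,7-tris(benzyloxy)-2-[4-(benzyloxy)phenyl]-8-bromo-4-(2-ethoxyethoxy)chromane
Product: 19 8-bromo-3,5,7,4'-tetra-O-benzylepiafzelechin-(4β→8)-5,7,4'-tri-O-benzyl-ent-epiafzelechin-(4α→8)-3,5,7,4'-tetra-O-benzylepiafzelechin
Conditions: BF3·OEt2 (0.5 equiv), 4 Å MS, CH2Cl2, −78 → −30 °C
Reagents that add atoms: none
Why: Lewis-acid-promoted flavan-4-yl cation coupling (intermolecular Friedel–Crafts alkylation), in which BF3 ionizes the 4-alkoxy group and the cation is attacked by the most nucleophilic free position, C8 of the middle ring A, anti to the 3-benzyloxy group so that the new C4 center is 3,4-trans (4β), while the bromine at C8 of the electrophile prevents its self-condensation.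

Step 15
Reactants: 19 protected bromo trimer
Product: 20 epiafzelechin-(4β→8)-ent-epiafzelechin-(4α→8)-epiafzelechin (CNP0191553.2)
Conditions: H2 (1 atm), Pd(OH)2/C, THF/MeOH/H2O, rt
Reagents that add atoms: none
Why: Catalytic hydrogenolysis over Pd(OH)2 on carbon should cleave all eleven benzyl ethers and the aryl C–Br bond in one operation without touching the interflavan bonds or any stereocenter.

Compound list
1 | 4-(benzyloxy)benzaldehyde | O=Cc1ccc(OCc2ccccc2)cc1 | starting material
2 | vinylmagnesium bromide | C=C[Mg]Br | starting material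
3 | rac-1-[4-(benzyloxy)phenyl]prop-2-en-1-ol | C=CC(O)c1ccc(OCc2ccccc2)cc1 | intermediate
4 | (S)-[4-(benzyloxy)phenyl][(2R)-oxiran-2-yl]methanol (erythro) | O[C@@H](c1ccc(OCc2ccccc2)cc1)[C@@H]4OC4 | intermediate
5 | 3,5-bis(benzyloxy)phenol | Oc1cc(OCc2ccccc2)cc(OCc2ccccc2)c1 | starting material
6 | (2R)-2-{(R)-[3,5-bis(benzyloxy)phenoxy][4-(benzyloxy)phenyl]methyl}oxirane (threo) | c1c(OCc2ccccc2)cc(OCc2ccccc2)cc1O[C@H](c1ccc(OCc2ccccc2)cc1)[C@@H]4OC4 | intermediate
7 | (2R,3R)-5,7-bis(benzyloxy)-2-[4-(benzyloxy)phenyl]chroman-3-ol | c1c(OCc2ccccc2)cc(OCc2ccccc2)c2c1O[C@H](c1ccc(OCc3ccccc3)cc1)[C@H](O)C2 | intermediate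
8 | (2R,3R)-5,7-bis(benzyloxy)-2-[4-(benzyloxy)phenyl]-8-bromochroman-3-ol | Brc1c(OCc2ccccc2)cc(OCc2ccccc2)c2c1O[C@H](c1ccc(OCc3ccccc3)cc1)[C@H](O)C2 | intermediate
9 | (2R,3R)-3,5,7-tris(benzyloxy)-2-[4-(benzyloxy)phenyl]-8-bromochromane | Brc1c(OCc2ccccc2)cc(OCc2ccccc2)c2c1O[C@H](c1ccc(OCc3ccccc3)cc1)[C@H](OCc1ccccc1)C2 | intermediate
10 | 8-lithio analogue of 9 (Fl–Li) | [Li]c1c(OCc2ccccc2)cc(OCc2ccccc2)c2c1O[C@H](c1ccc(OCc3ccccc3)cc1)[C@H](OCc1ccccc1)C2 | intermediate (not isolated)
11 | (2R,3R)-3,5,7-tris(benzyloxy)-2-[4-(benzyloxy)phenyl]chromane-8-carbaldehyde (Fl–CHO) | O=Cc1c(OCc2ccccc2)cc(OCc2ccccc2)c2c1O[C@H](c1ccc(OCc3ccccc3)cc1)[C@H](OCc1ccccc1)C2 | intermediate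
12 | 1-[4-(benzyloxy)phenyl]ethan-1-one | CC(=O)c1ccc(OCc2ccccc2)cc1 | starting material
13 | (E)-1-[4-(benzyloxy)phenyl]-3-Fl-prop-2-en-1-one | O=C(c1ccc(OCc2ccccc2)cc1)/C=C/c1c(OCc2ccccc2)cc(OCc2ccccc2)c2c1O[C@H](c1ccc(OCc3ccccc3)cc1)[C@H](OCc1ccccc1)C2 | intermediate
14 | [4-(benzyloxy)phenyl][(2S,3R)-3-Fl-oxiran-2-yl]methanone (trans) | O=C(c1ccc(OCc2ccccc2)cc1)[C@H]4O[C@@H]4c1c(OCc2ccccc2)cc(OCc2ccccc2)c2c1O[C@H](c1ccc(OCc3ccccc3)cc1)[C@H](OCc1ccccc1)C2 | intermediate
15 | (R)-[4-(benzyloxy)phenyl][(2R,3R)-3-Fl-oxiran-2-yl]methanol (erythro) | O[C@H](c1ccc(OCc2ccccc2)cc1)[C@H]4O[C@@H]4c1c(OCc2ccccc2)cc(OCc2ccccc2)c2c1O[C@H](c1ccc(OCc3ccccc3)cc1)[C@H](OCc1ccccc1)C2 | intermediate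
16 | (2S,3R)-2-{(S)-[3,5-bis(benzyloxy)phenoxy][4-(benzyloxy)phenyl]methyl}-3-Fl-oxirane (threo; trans-epoxide) | c1c(OCc2ccccc2)cc(OCc2ccccc2)cc1O[C@@H](c1ccc(OCc2ccccc2)cc1)[C@H]4O[C@@H]4c1c(OCc2ccccc2)cc(OCc2ccccc2)c2c1O[C@H](c1ccc(OCc3ccccc3)cc1)[C@H](OCc1ccccc1)C2 | intermediate
17 | 5,7,4'-tri-O-benzyl-ent-epiafzelechin-(4α→8)-3,5,7,4'-tetra-O-benzylepiafzelechin (middle unit 2S,3S,4S; free 3-OH) | c1c(OCc2ccccc2)cc(OCc2ccccc2)c2c1O[C@@H](c1ccc(OCc3ccccc3)cc1)[C@@H](O)[C@@H]2c1c(OCc2ccccc2)cc(OCc2ccccc2)c2c1O[C@H](c1ccc(OCc3ccccc3)cc1)[C@H](OCc1ccccc1)C2 | intermediate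
18 | (2R,3R,4S)-3,5,7-tris(benzyloxy)-2-[4-(benzyloxy)phenyl]-8-bromo-4-(2-ethoxyethoxy)chromane | Brc1c(OCc2ccccc2)cc(OCc2ccccc2)c2c1O[C@H](c1ccc(OCc3ccccc3)cc1)[C@H](OCc1ccccc1)[C@H]2OCCOCC | intermediate
19 | 8-bromo-3,5,7,4'-tetra-O-benzylepiafzelechin-(4β→8)-5,7,4'-tri-O-benzyl-ent-epiafzelechin-(4α→8)-3,5,7,4'-tetra-O-benzylepiafzelechin | Brc1c(OCc2ccccc2)cc(OCc2ccccc2)c2c1O[C@H](c1ccc(OCc3ccccc3)cc1)[C@H](OCc1ccccc1)[C@H]2c1c(OCc2ccccc2)cc(OCc2ccccc2)c2c1O[C@@H](c1ccc(OCc3ccccc3)cc1)[C@@H](O)[C@@H]2c1c(OCc2ccccc2)cc(OCc2ccccc2)c2c1O[C@H](c1ccc(OCc3ccccc3)cc1)[C@H](OCc1ccccc1)C2 | intermediate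
20 | epiafzelechin-(4β→8)-ent-epiafzelechin-(4α→8)-epiafzelechin (CNP0191553.2) | Oc1ccc([C@H]2Oc3cc(O)cc(O)c3[C@H](c3c(O)cc(O)c4c3O[C@@H](c3ccc(O)cc3)[C@@H](O)[C@@H]4c3c(O)cc(O)c4c3O[C@H](c3ccc(O)cc3)[C@H](O)C4)[C@H]2O)cc1 | target

Total step count: 15. Longest linear sequence: 14 steps (steps 1–12, then 14 and 15); step 13 is a one-step branch from 9.

Steps most likely to fail

Step 12 (ring closure). Once the C4–O bond ionizes, a 1,2-hydride shift from C3 (Meinwald-type rearrangement to the benzyl ketone), loss of the C2 aryl ether or intermolecular alkylation may outrun capture by the tethered arene. The fallback makes the middle–bottom bond by the classical intermolecular flavan-4-yl cation coupling; it sets out from 3 (its (S)-enantiomer, left unreacted by step 2) and from 7 and comes back at 17. The (S)-alcohol would be epoxidized with Ti(OiPr)4, D-(−)-DIPT and t-BuOOH to (R)-[4-(benzyloxy)phenyl][(2S)-oxiran-2-yl]methanol F1, etherified with 5 (PPh3, DIAD) to (2S)-2-{(S)-[3,5-bis(benzyloxy)phenoxy][4-(benzyloxy)phenyl]methyl}oxirane F2, and cyclized (AuCl3, AgOTf) to (2S,3S)-5,7-bis(benzyloxy)-2-[4-(benzyloxy)phenyl]chroman-3-ol F3, the enantiomer of 7. DDQ and 2-ethoxyethanol would convert this into (2S,3S,4R)-5,7-bis(benzyloxy)-2-[4-(benzyloxy)phenyl]-4-(2-ethoxyethoxy)chroman-3-ol F4. Separately, 7 would be benzylated (NaH, BnBr) to (2R,3R)-3,5,7-tris(benzyloxy)-2-[4-(benzyloxy)phenyl]chromane F5. TMSOTf-catalysed coupling of the ethoxyethyl ether with an excess of this nucleophile in CH2Cl2 at −78 °C should then give 17 by attack of its C8 anti to the 3-hydroxyl of the cation.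

Step 11 (Mitsunobu etherification). The oxyphosphonium ion of the 4-benzyloxybenzylic alcohol may ionize before the phenoxide displaces it, eroding the inversion at C2, or the acid-sensitive oxirane may be opened. The fallback forms the ether from the oxygen side with retention; it sets out from 14 and comes back at 16. Reagent-controlled Corey–Bakshi–Shibata reduction of 14 ((S)-Me-CBS oxazaborolidine, catecholborane, toluene, −78 °C, aryl acting as the large group) should override the chelate preference and give the threo epimer (S)-[4-(benzyloxy)phenyl][(2R,3R)-3-Fl-oxiran-2-yl]methanol F6. Ullmann-type O-arylation of this alcohol with 1-iodo-3,5-bis(benzyloxy)benzene (CuI, 3,4,7,8-tetramethyl-1,10-phenanthroline, Cs2CO3, toluene, 80 °C) leaves the carbinol carbon untouched and should give 16.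

Step 9 (Juliá–Colonna epoxidation). Conjugate addition of hydroperoxide to an enone whose β-aryl group is electron-rich and doubly ortho-substituted may be too slow inside the polypeptide, giving low conversion or poor facial control. The fallback replaces the nucleophilic epoxidation by a hydroxyl-directed one; it sets out from 13 and comes back at 15, bypassing 14. Luche reduction (NaBH4, CeCl3·7H2O, MeOH/THF, −40 °C) would give (E)-1-[4-(benzyloxy)phenyl]-3-Fl-prop-2-en-1-ol F7 as both carbinol epimers. Sharpless epoxidation under kinetic-resolution conditions with D-(−)-DIPT should then convert only the (S)-carbinol epimer, anti-selectively, into 15.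

Further compounds
F1 | step 12 | (R)-[4-(benzyloxy)phenyl][(2S)-oxiran-2-yl]methanol | O[C@H](c1ccc(OCc2ccccc2)cc1)[C@H]4OC4
F2 | step 12 | (2S)-2-{(S)-[3,5-bis(benzyloxy)phenoxy][4-(benzyloxy)phenyl]methyl}oxirane | c1c(OCc2ccccc2)cc(OCc2ccccc2)cc1O[C@@H](c1ccc(OCc2ccccc2)cc1)[C@H]4OC4
F3 | step 12 | (2S,3S)-5,7-bis(benzyloxy)-2-[4-(benzyloxy)phenyl]chroman-3-ol | c1c(OCc2ccccc2)cc(OCc2ccccc2)c2c1O[C@@H](c1ccc(OCc3ccccc3)cc1)[C@@H](O)C2
F4 | step 12 | (2S,3S,4R)-5,7-bis(benzyloxy)-2-[4-(benzyloxy)phenyl]-4-(2-ethoxyethoxy)chroman-3-ol | c1c(OCc2ccccc2)cc(OCc2ccccc2)c2c1O[C@@H](c1ccc(OCc3ccccc3)cc1)[C@@H](O)[C@@H]2OCCOCC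
F5 | step 12 | (2R,3R)-3,5,7-tris(benzyloxy)-2-[4-(benzyloxy)phenyl]chromane | c1c(OCc2ccccc2)cc(OCc2ccccc2)c2c1O[C@H](c1ccc(OCc3ccccc3)cc1)[C@H](OCc1ccccc1)C2
F6 | step 11 | (S)-[4-(benzyloxy)phenyl][(2R,3R)-3-Fl-oxiran-2-yl]methanol (threo) | O[C@@H](c1ccc(OCc2ccccc2)cc1)[C@H]4O[C@@H]4c1c(OCc2ccccc2)cc(OCc2ccccc2)c2c1O[C@H](c1ccc(OCc3ccccc3)cc1)[C@H](OCc1ccccc1)C2
F7 | step 9 | (E)-1-[4-(benzyloxy)phenyl]-3-Fl-prop-2-en-1-ol (both carbinol epimers) | OC(c1ccc(OCc2ccccc2)cc1)/C=C/c1c(OCc2ccccc2)cc(OCc2ccccc2)c2c1O[C@H](c1ccc(OCc3ccccc3)cc1)[C@H](OCc1ccccc1)C2
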